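The route rests on cutting C3–C4 of ring A (kaurane numbering; ring A = C1–C5, C10). The gem-dimethyl quaternary C4 is treated as a hydroalkylated isopropenyl group, so C5 and its isopropenyl unit come from (S)-carvone. In the key step hydrogen-atom transfer to the isopropenyl CH2 of iodide 3 creates the second C4 methyl and the tertiary C4 radical, which nickel couples with the C3 iodide: ring A closes trans-fused on the carvone ring. That ring is then cleaved, excising its enone carbon, to lactone 8 (C7 and C9 differentiated); sulfone alkylation attaches cyclopentenone fragment 15, a Nozaki–Hiyama–Kishi reaction closes the ten-membered ring at C7–C8, and C11 hydroxylation and C16 methylenation finish.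

Key step: step 3

Remark on numbering: kaurane numbering is used throughout. C4 carries the two methyls, C10 the angular methyl C20; C9 and C15 are ketones, C11 the carbinol, C7 the acetoxy carbinol, C13 the bridgehead CH, C8=C14 the ring alkene, C16=C17 the methylene. The ten-membered ring is C5–C6–C7–C8–C14–C13–C12–C11–C9–C10; ring D is C8–C14–C13–C16–C15.
Assumption: 1 and 10 are bought as single enantiomers. The epoxide configuration of 5, C11 of 16 and C16 of 23/24 are inconsequential.

Step 1
Reactants: 1 (S)-(+)-carvone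
Product: 2 (5S,6R)-6-methylcarvone
Conditions: LiN(i-Pr)2, THF, −78 °C; MeI, −78 → −20 °C
Reagents that add atoms: iodomethane CI
Why: Kinetic α′-deprotonation at C6 and enolate methylation install the future C20; the methyl should enter mainly trans to the isopropenyl group, but this centre is re-enolised in step 2, so both epimers converge.

Step 2
Reactants: 2 (5S,6R)-6-methylcarvone
Product: 3 (5R,6R)-6-(3-iodopropyl)-2,6-dimethyl-5-(prop-1-en-2-yl)cyclohex-2-en-1-one
Conditions: LiN(i-Pr)2, THF, −78 → 0 °C; I(CH2)3I (5 equiv), DMPU, −78 °C → rt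
Reagents that add atoms: 1,3-diiodopropane ICCCI
Why: Alkylation of the fully substituted lithium enolate builds the C10 quaternary centre; the electrophile should approach anti to the neighbouring C5 isopropenyl group, placing the iodopropyl chain (C1–C3) trans and the methyl cis to it, and the excess of diiodide should suppress double alkylation.

Step 3
Reactants: 3 (5R,6R)-6-(3-iodopropyl)-2,6-dimethyl-5-(prop-1-en-2-yl)cyclohex-2-en-1-one
Product: 4 (4aR,8aR)-2,5,5,8a-tetramethyl-4a,5,6,7,8,8a-hexahydronaphthalen-1(4H)-one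
Conditions: Mn(dpm)3 (20 mol%, dpm = dipivaloylmethanate), Ni(acac)2 (10 mol%), PhSiH3, K2CO3, (CF3)2CHOH, ClCH2CH2Cl/propylene carbonate, 0.01 M, rt
Reagents that add atoms: none
Why: Proposed new method: ring-closing version of the manganese/nickel dual-catalytic Markovnikov hydroalkylation of unactivated olefins with alkyl iodides, whose closest known relative is the intermolecular MHAT–nickel coupling that makes quaternary carbons from 1,1-disubstituted alkenes and primary iodides. A manganese hydride formed from Mn(dpm)3 and PhSiH3 transfers a hydrogen atom to the terminal CH2 of the isopropenyl group, giving the tertiary C4 radical and the second C4 methyl; low-valent nickel activates the primary C3–I bond, captures the C4 radical and forms C3–C4 by reductive elimination. Ring A therefore closes as a six-membered ring by C(sp3)–C(sp3) coupling through a seven-membered nickelacycle, not by radical addition to a π bond. No new stereocentre arises (C4 carries two methyls), and the trans ring fusion is fixed by the trans relation of the C10 chain and the C5 isopropenyl group set in step 2. The step needs HAT at the electron-rich 1,1-disubstituted alkene in preference to the trisubstituted, electron-poor enone alkene, which the known preference of such hydrides for terminal donor alkenes should secure. Ring closure must also outrun plain reduction of alkene or iodide, which the 1,6-placement of both partners on one rigid ring and high dilution favour.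

Step 4
Reactants: 4 (4aR,8aR)-2,5,5,8a-tetramethyl-4a,5,6,7,8,8a-hexahydronaphthalen-1(4H)-one
Product: 5 (4aR,8aR)-2,3-epoxy-2,5,5,8a-tetramethyloctahydronaphthalen-1(2H)-one (epoxide anti to the 8a-methyl)
Conditions: 30% H2O2, NaOH (cat.), MeOH, 0 °C → rt
Reagents that add atoms: hydrogen peroxide OO
Why: Weitz–Scheffer nucleophilic epoxidation of the enone, hydroperoxide adding to the β-carbon anti to the C5 substituent; the epoxide configuration is immaterial because both carbons are cleaved in step 5.

Step 5
Reactants: 5 (4aR,8aR)-2,3-epoxy-2,5,5,8a-tetramethyloctahydronaphthalen-1(2H)-one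
Product: 6 (1R,2R)-1,3,3-trimethyl-2-(2-oxoethyl)cyclohexane-1-carboxylic acid
Conditions: H5IO6, THF/H2O, rt
Reagents that add atoms: orthoperiodic acid OI(=O)(O)(O)(O)O; water O
Why: Acid-mediated hydration of the epoxide and two Malaprade-type periodate cleavages of the resulting α,β-dihydroxy ketone excise the old enone α-carbon and its methyl as acetic acid, leaving C9 as the acid and C7 as the aldehyde without touching C5 or C10.

Step 6
Reactants: 6 (1R,2R)-1,3,3-trimethyl-2-(2-oxoethyl)cyclohexane-1-carboxylic acid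
Product: 8 (4aR,8aR)-5,5,8a-trimethyloctahydro-1H-isochromen-1-one, via hydroxy acid 7 (not isolated)
Conditions: NaBH4, EtOH/H2O, 0 °C; then 2 M HCl, THF, 50 °C
Reagents that add atoms: none
Why: Borohydride reduces only the aldehyde of the carboxylate salt and acidification closes the δ-lactone (Fischer-type lactonisation), which stores C7 as an alkoxy carbon and C9 as an acyl carbon.

Step 7
Reactants: 8 (4aR,8aR)-5,5,8a-trimethyloctahydro-1H-isochromen-1-one
Product: 9 1-[(1R,2R)-2-(2-hydroxyethyl)-1,3,3-trimethylcyclohexyl]-2-(phenylsulfonyl)ethan-1-one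
Conditions: PhSO2CH3, n-BuLi, THF, −78 °C; add 8, −78 → 0 °C; aq NH4Cl
Reagents that add atoms: methyl phenyl sulfone CS(=O)(=O)c1ccccc1
Why: Claisen-type acylation of the sulfonyl carbanion by the lactone gives the β-keto sulfone (C11 installed, C7–OH released), and immediate deprotonation of the product prevents a second addition to the hindered C9 carbonyl.

Step 8
Reactants: 10 (R)-4-(tert-butyldimethylsilyloxy)cyclopent-2-en-1-one
Product: 12 (R)-4-(hydroxymethyl)cyclopent-2-en-1-one, via methanol adduct 11 (not isolated)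
Conditions: hν (350 nm), Ph2CO (cat.), MeOH, rt; evaporate; DBU, CH2Cl2, 0 °C
Reagents that add atoms: methanol CO
Why: Benzophenone-sensitised radical conjugate addition of the hydroxymethyl radical to the enone β-carbon anti to the silyloxy group sets C13, and E1cB loss of silanolate then shifts the enone, so the C–O stereocentre of 10 is traded for the C13–C12 stereocentre.

Step 9
Reactants: 12 (R)-4-(hydroxymethyl)cyclopent-2-en-1-one
Product: 13 (R)-4-(hydroxymethyl)-2-iodocyclopent-2-en-1-one
Conditions: I2, pyridine, CH2Cl2, rt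
Reagents that add atoms: iodine II
Why: α-Iodination of the enone (pyridine conjugate addition, iodination of the enolate, elimination) places the C8 iodide needed for the ring-closing coupling.

Step 10
Reactants: 13 (R)-4-(hydroxymethyl)-2-iodocyclopent-2-en-1-one
Product: 14 [(8R)-6-iodo-1,4-dioxaspiro[4.4]non-6-en-8-yl]methanol
Conditions: HOCH2CH2OH, TsOH (cat.), benzene, reflux (Dean–Stark)
Reagents that add atoms: ethylene glycol OCCO
Why: Acid-catalysed ketalisation of the α-iodo enone (the α-halogen holds the double bond in place) masks C15, so that C9 is later the only enolisable ketone.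

Step 11
Reactants: 14 [(8R)-6-iodo-1,4-dioxaspiro[4.4]non-6-en-8-yl]methanol
Product: 15 (8R)-6-iodo-8-(iodomethyl)-1,4-dioxaspiro[4.4]non-6-ene
Conditions: I2, PPh3, imidazole, CH2Cl2, 0 °C → rt
Reagents that add atoms: iodine II
Why: Appel-type iodination of the primary alcohol under imidazole buffering, which the ketal and the vinyl iodide tolerate.

Step 12
Reactants: 9 1-[(1R,2R)-2-(2-hydroxyethyl)-1,3,3-trimethylcyclohexyl]-2-(phenylsulfonyl)ethan-1-one; 15 (8R)-6-iodo-8-(iodomethyl)-1,4-dioxaspiro[4.4]non-6-ene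
Product: 16 1-[(1R,2R)-2-(2-hydroxyethyl)-1,3,3-trimethylcyclohexyl]-3-[(8S)-6-iodo-1,4-dioxaspiro[4.4]non-6-en-8-yl]-2-(phenylsulfonyl)propan-1-one (C2 epimers)
Conditions: Cs2CO3, DMF, 40 °C
Reagents that add atoms: none
Why: SN2 C-alkylation of the soft β-keto sulfone anion by the primary iodide forms C11–C12; carbonate does not ionise the primary alcohol, the vinyl iodide is inert, and the C11 configuration is irrelevant.

Step 13
Reactants: 16 (sulfone of step 12)
Product: 17 1-[(1R,2R)-2-(2-hydroxyethyl)-1,3,3-trimethylcyclohexyl]-3-[(8R)-6-iodo-1,4-dioxaspiro[4.4]non-6-en-8-yl]propan-1-one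
Conditions: SmI2, THF/MeOH, −78 °C
Reagents that add atoms: none
Why: Reductive desulfonylation of the β-keto sulfone through the samarium enolate; at −78 °C without HMPA the vinyl iodide and the ketal should stay intact.

Step 14
Reactants: 17 (hydroxy ketone of step 13)
Product: 18 2-[(1R,2R)-2-{3-[(8R)-6-iodo-1,4-dioxaspiro[4.4]non-6-en-8-yl]propanoyl}-2,6,6-trimethylcyclohexyl]acetaldehyde
Conditions: Dess–Martin periodinane, NaHCO3, CH2Cl2, 0 °C → rt
Reagents that add atoms: none
Why: Buffered hypervalent-iodine oxidation of the primary alcohol gives the C7 aldehyde and spares the ketal and the vinyl iodide.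

Step 15
Reactants: 18 (keto aldehyde of step 14)
Product: 19 (5R,7R,10R,13R)-7-hydroxy-17-nor-8,9-secokaur-8(14)-ene-9,15-dione 15-(ethylene ketal)
Conditions: CrCl2 (10 equiv), NiCl2 (2 mol%), DMSO/THF, 0.003 M, rt
Reagents that add atoms: none
Why: Nozaki–Hiyama–Kishi reaction: nickel inserts into the C8–I bond, transmetalation gives the vinylchromium species, which adds to the aldehyde but not to the hindered C9 ketone and closes the ten-membered ring at C7–C8; C7 is set under conformational control of the forming ring, and the 7R carbinol (hydroxyl turned away from the C15 ketal) is expected to be favoured.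

Step 16
Reactants: 19 (macrocyclic alcohol of step 15)
Product: 20 (5R,7R,10R,13R)-7-acetoxy-17-nor-8,9-secokaur-8(14)-ene-9,15-dione 15-(ethylene ketal)
Conditions: Ac2O, DMAP, pyridine, CH2Cl2, rt
Reagents that add atoms: acetic anhydride CC(=O)OC(C)=O
Why: DMAP-catalysed acetylation of the only hydroxyl group.

Step 17
Reactants: 20 (acetate of step 16)
Product: 22 (5R,7R,10R,11S,13R)-7-acetoxy-11-hydroxy-17-nor-8,9-secokaur-8(14)-ene-9,15-dione, via hydroxy ketal 21 (not isolated)
Conditions: KN(SiMe3)2, THF, −78 °C; 2-(phenylsulfonyl)-3-phenyloxaziridine, −78 °C; then 1 M HCl, THF, rt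
Reagents that add atoms: 2-(phenylsulfonyl)-3-phenyloxaziridine O=S(=O)(c1ccccc1)N1OC1c1ccccc1; water O
Why: With C10 quaternary and C15 masked, the C9 ketone can enolise only toward C11 and is more acidic than the acetate, so enolate oxidation by the N-sulfonyloxaziridine hydroxylates C11 alone, the oxidant attacking the outer face of the ring enolate (11S expected); dilute acid then hydrolyses the ketal to the C15 enone.

Step 18
Reactants: 22 (hydroxy enone of step 17)
Product: 25 (5R,7R,10R,11S,13S)-7-acetoxy-11-hydroxy-8,9-secokaura-8(14),16-diene-9,15-dione, via Mannich base 23 (not isolated), via ammonium iodide 24 (not isolated)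
Conditions: LiN(SiMe3)2 (2.2 equiv), THF, −78 °C; Eschenmoser's salt, −78 → 0 °C; then MeI, CH2Cl2, rt; aq NaHCO3
Reagents that add atoms: Eschenmoser's salt C=[N+](C)C.[I-]
Why: Eschenmoser methylenation: the C11 hydroxyl is first protected as its alkoxide, then kinetic α′-deprotonation of the cyclopentenone at C16 (the only sp3 α-carbon of C15), Mannich reaction, N-methylation and E1cB loss of trimethylamine install the C16=C17 methylene without touching a stereocentre.

Compound list
1 | (S)-(+)-carvone, (5S)-2-methyl-5-(prop-1-en-2-yl)cyclohex-2-en-1-one | O=C1C[C@@H](C(C)=C)CC=C1C | starting material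
2 | (5S,6R)-2,6-dimethyl-5-(prop-1-en-2-yl)cyclohex-2-en-1-one (trans-6-methylcarvone) | O=C1[C@H](C)[C@@H](C(C)=C)CC=C1C | intermediate
3 | (5R,6R)-6-(3-iodopropyl)-2,6-dimethyl-5-(prop-1-en-2-yl)cyclohex-2-en-1-one | O=C1[C@](C)(CCCI)[C@@H](C(C)=C)CC=C1C | intermediate
4 | (4aR,8aR)-2,5,5,8a-tetramethyl-4a,5,6,7,8,8a-hexahydronaphthalen-1(4H)-one (trans-fused) | O=C1[C@]2(C)CCCC(C)(C)[C@H]2CC=C1C | intermediate
5 | (4aR,8aR)-2,3-epoxy-2,5,5,8a-tetramethyloctahydronaphthalen-1(2H)-one, epoxide anti to the 8a-methyl | O=C1[C@]2(C)CCCC(C)(C)[C@H]2C[C@@H]3O[C@]13C | intermediate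
6 | (1R,2R)-1,3,3-trimethyl-2-(2-oxoethyl)cyclohexane-1-carboxylic acid | OC(=O)[C@]1(C)CCCC(C)(C)[C@H]1CC=O | intermediate
7 | (1R,2R)-2-(2-hydroxyethyl)-1,3,3-trimethylcyclohexane-1-carboxylic acid | OC(=O)[C@]1(C)CCCC(C)(C)[C@H]1CCO | intermediate (not isolated)
8 | (4aR,8aR)-5,5,8a-trimethyloctahydro-1H-isochromen-1-one (trans-fused δ-lactone) | O=C1[C@]2(C)CCCC(C)(C)[C@H]2CCO1 | intermediate
9 | 1-[(1R,2R)-2-(2-hydroxyethyl)-1,3,3-trimethylcyclohexyl]-2-(phenylsulfonyl)ethan-1-one | O=C(CS(=O)(=O)c1ccccc1)[C@]1(C)CCCC(C)(C)[C@H]1CCO | intermediate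
10 | (R)-4-(tert-butyldimethylsilyloxy)cyclopent-2-en-1-one | O=C1C=C[C@H](O[Si](C)(C)C(C)(C)C)C1 | starting material
11 | (3S,4R)-4-(tert-butyldimethylsilyloxy)-3-(hydroxymethyl)cyclopentan-1-one (trans) | O=C1C[C@@H](CO)[C@H](O[Si](C)(C)C(C)(C)C)C1 | intermediate (not isolated)
12 | (R)-4-(hydroxymethyl)cyclopent-2-en-1-one | O=C1C=C[C@H](CO)C1 | intermediate
13 | (R)-4-(hydroxymethyl)-2-iodocyclopent-2-en-1-one | O=C1C(I)=C[C@H](CO)C1 | intermediate
14 | [(8R)-6-iodo-1,4-dioxaspiro[4.4]non-6-en-8-yl]methanol | IC1=C[C@H](CO)CC12OCCO2 | intermediate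
15 | (8R)-6-iodo-8-(iodomethyl)-1,4-dioxaspiro[4.4]non-6-ene | IC1=C[C@H](CI)CC12OCCO2 | intermediate
16 | 1-[(1R,2R)-2-(2-hydroxyethyl)-1,3,3-trimethylcyclohexyl]-3-[(8S)-6-iodo-1,4-dioxaspiro[4.4]non-6-en-8-yl]-2-(phenylsulfonyl)propan-1-one (C2 epimers) | O=C(C(C[C@H]1C=C(I)C2(OCCO2)C1)S(=O)(=O)c1ccccc1)[C@]1(C)CCCC(C)(C)[C@H]1CCO | intermediate
17 | 1-[(1R,2R)-2-(2-hydroxyethyl)-1,3,3-trimethylcyclohexyl]-3-[(8R)-6-iodo-1,4-dioxaspiro[4.4]non-6-en-8-yl]propan-1-one | O=C(CC[C@H]1C=C(I)C2(OCCO2)C1)[C@]1(C)CCCC(C)(C)[C@H]1CCO | intermediate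
18 | 2-[(1R,2R)-2-{3-[(8R)-6-iodo-1,4-dioxaspiro[4.4]non-6-en-8-yl]propanoyl}-2,6,6-trimethylcyclohexyl]acetaldehyde | O=C(CC[C@H]1C=C(I)C2(OCCO2)C1)[C@]1(C)CCCC(C)(C)[C@H]1CC=O | intermediate
19 | (5R,7R,10R,13R)-7-hydroxy-17-nor-8,9-secokaur-8(14)-ene-9,15-dione 15-(ethylene ketal) | C1C4(OCCO4)C3=C[C@@H]1CCC(=O)[C@]5(C)CCCC(C)(C)[C@H]5C[C@H]3O | intermediate
20 | (5R,7R,10R,13R)-7-acetoxy-17-nor-8,9-secokaur-8(14)-ene-9,15-dione 15-(ethylene ketal) | C1C4(OCCO4)C3=C[C@@H]1CCC(=O)[C@]5(C)CCCC(C)(C)[C@H]5C[C@H]3OC(C)=O | intermediate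
21 | (5R,7R,10R,11S,13R)-7-acetoxy-11-hydroxy-17-nor-8,9-secokaur-8(14)-ene-9,15-dione 15-(ethylene ketal) | C1C4(OCCO4)C3=C[C@@H]1C[C@H](O)C(=O)[C@]5(C)CCCC(C)(C)[C@H]5C[C@H]3OC(C)=O | intermediate (not isolated)
22 | (5R,7R,10R,11S,13R)-7-acetoxy-11-hydroxy-17-nor-8,9-secokaur-8(14)-ene-9,15-dione | C1C(=O)C3=C[C@@H]1C[C@H](O)C(=O)[C@]5(C)CCCC(C)(C)[C@H]5C[C@H]3OC(C)=O | intermediate
23 | 16-[(dimethylamino)methyl] derivative of 22 (C16 epimers, other centres as in 22) | CN(C)CC1C(=O)C3=C[C@@H]1C[C@H](O)C(=O)[C@]5(C)CCCC(C)(C)[C@H]5C[C@H]3OC(C)=O | intermediate (not isolated)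
24 | N-methyl ammonium iodide of 23 | C[N+](C)(C)CC1C(=O)C3=C[C@@H]1C[C@H](O)C(=O)[C@]5(C)CCCC(C)(C)[C@H]5C[C@H]3OC(C)=O.[I-] | intermediate (not isolated)
25 | (5R,7R,10R,11S,13S)-7-acetoxy-11-hydroxy-8,9-secokaura-8(14),16-diene-9,15-dione (CNP0159088.1) | C=C1C(=O)C2=C[C@@H]1C[C@H](O)C(=O)[C@]1(C)CCCC(C)(C)[C@H]1C[C@H]2OC(C)=O | target

Total step count: 18. Longest linear sequence: 14 steps (steps 1–7, then 12–18); the cyclopentenone branch (steps 8–11) is 4 steps.

Steps most likely to fail

Step 3 (proposed method). Ring closure may lose to plain hydrogenation of the isopropenyl group, to reduction of the C–I bond, or to HAT reduction of the enone. The fallback uses known chemistry, sets out from 2 and returns at 4. The enolate of 2 is alkylated with tert-butyl 2-(bromomethyl)acrylate to give the carvone acrylate F1. An iron-hydride MHAT-initiated Giese cyclisation (Fe(acac)3, PhSiH3, EtOH/ethylene glycol, 60 °C) then forms the same C3–C4 bond by 6-endo addition of the tertiary C4 radical to the acrylate CH2, giving the decalin ester F2 (C2 epimers). TFA liberates the decalin acid F3, which is converted into its N-acyloxypyridine-2-thione ester, the Barton ester F4, and reduced by Barton decarboxylation (t-BuSH, hν) to 4.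

Step 15. The ring-closing addition may show poor facial selectivity at C7, since the new centre is controlled only by the conformation of the forming ten-membered ring. The fallback sets out from 19 (as its C7-epimer mixture) and returns at 19. The mixture is oxidised (Dess–Martin periodinane) to the C7 enone F5, and C7 is then set by reagent control in a Corey–Bakshi–Shibata reduction (catecholborane, the oxazaborolidine antipode chosen to deliver 7R). The hindered C9 ketone should react more slowly than the enone carbonyl.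

Step 17. Enolate oxidation may show poor facial selectivity at C11, or the acetate may be deprotonated in competition. The fallback sets out from 21 (crude C11-epimer mixture, taken before the acid treatment) and returns at 21, which is hydrolysed to 22 as in step 17. The mixture is oxidised (Dess–Martin periodinane) to the 9,11-diketone F6, and Noyori asymmetric transfer hydrogenation (RuCl(p-cymene)(TsDPEN), HCO2H/Et3N, catalyst antipode chosen to deliver 11S) reduces only the unhindered C11 carbonyl next to the neopentyl C9 ketone.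

Further compounds
F1 | step 3 | tert-butyl 2-{[(1R,6R)-1,3-dimethyl-2-oxo-6-(prop-1-en-2-yl)cyclohex-3-en-1-yl]methyl}acrylate | O=C1[C@](C)(CC(=C)C(=O)OC(C)(C)C)[C@@H](C(C)=C)CC=C1C
F2 | step 3 | tert-butyl ester of 4 carrying CO2t-Bu at C2 of ring A (position 7 of the naphthalenone, epimers) | O=C1[C@]2(C)CC(C(=O)OC(C)(C)C)CC(C)(C)[C@H]2CC=C1C
F3 | step 3 | carboxylic acid from F2 | O=C1[C@]2(C)CC(C(=O)O)CC(C)(C)[C@H]2CC=C1C
F4 | step 3 | 2-thioxopyridin-1(2H)-yl ester of F3 (Barton ester) | O=C1[C@]2(C)CC(C(=O)ON3C=CC=CC3=S)CC(C)(C)[C@H]2CC=C1C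
F5 | step 15 | (5R,10R,13R)-17-nor-8,9-secokaur-8(14)-ene-7,9,15-trione 15-(ethylene ketal) | C1C4(OCCO4)C3=C[C@@H]1CCC(=O)[C@]5(C)CCCC(C)(C)[C@H]5CC3=O
F6 | step 17 | 7-acetoxy-17-nor-8,9-secokaur-8(14)-ene-9,11,15-trione 15-(ethylene ketal), other centres as in 20 | C1C4(OCCO4)C3=C[C@@H]1CC(=O)C(=O)[C@]5(C)CCCC(C)(C)[C@H]5C[C@H]3OC(C)=O
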